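# Proposed synthesis of 7,9-bis(angeloyloxy)longipinan-1-one (CNP0283599.1)

## The problem

The target is a longipinane. Its carbon perimeter C1–C2–…–C11–C1 is closed by two cross-ring bonds, C4–C10 and C5–C11, so that a cyclobutane (C4, C5, C11, C10) is shared by a bicyclo[3.1.1]heptan-1-one (bridge C1–C2–C3) and a bicyclo[4.1.1]octane (bridge C6–C7–C8–C9). C1 is the ketone, C3 and C10 carry methyl groups, C6 a gem-dimethyl group, and C7 and C9 the angelate esters.

Of the seven stereocentres, the four of the cage (C4, C5, C10, C11) fix one another once the rings exist. The open questions are the absolute sense of the cage and the three centres outside it (C3, C7, C9).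

C3 has its methyl group on the side of the C5–H bridge and its hydrogen under the C10 methyl group. No external reagent reaches that face, so the hydrogen cannot be the substituent that arrives last; the methyl group has to be.

C7 and C9 sit on a bridge that lies almost in the local mirror plane of the cage. The substrate therefore gives next to no facial bias at C7. C9 can be set from C7 by an internally delivered hydride, because the two oxygens are trans.

The angelates isomerise to tiglates and are Michael acceptors, so they go on last. The cage ketone is robust once made, because C11 is a bridgehead and C10 is quaternary, so neither can enolise.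

The feature that invites a short route is that C10 and C11 are the α-carbons of the oxygenated carbons C9 and C1. The bond between them is a 1,4-dioxygenated, like-polarity linkage that no enolate-plus-electrophile pairing makes directly. One-electron coupling of two enolates can make it in one step from a cis-fused bicycle in which C4–C5 is the ring fusion.

## Retrosynthesis

**Ester C–O bonds.** Target 24 is cut at both ester oxygens to diol 22 and angelic acid 23. Acylation is placed last because every earlier step (base, cuprate, borohydride, peroxide) would attack or isomerise a (Z)-2-methylbut-2-enoate. The forward step must acylate two neopentyl-type carbinols without Z-to-E isomerisation.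

**C9–H and C7–O.** Diol 22 is traced to β-hydroxy ketone 21 (C9–H bond) and 21 to enone 19 (C7–O bond). Cutting C7–O on an enone, and not C9–O, lets one oxygen direct the other: a boron-bound C7 alkoxide delivers hydride to C9 on its own face and gives the trans-diol. The C7 oxygen itself cannot be placed by the substrate, because the bridge faces differ only in whether C4–H or C11–H flanks them. A chiral copper–boryl catalyst is asked to choose the face, and oxidation of the C–B bond then proceeds with retention.

**C3–CH3.** Enone 19 is cut at the C3–methyl bond to bis-enone 18. The neighbouring cut, C3–H (hydrogenation of a 3-methyl enone), was rejected: hydrogen, hydride or a hydrogen atom would all enter from the open C5–H side and give the C3 epimer. A directing hydroxyl at C1 would have to hold the metal under the C10 methyl group. A methyl cuprate entering from the open side gives the required configuration, as such reagents do with nopinone-derived enones. The C3 methyl group is therefore left off until after the cage is closed. The forward step must distinguish the upper enone (C3 secondary, one open face) from the lower one (C7 neopentylic).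

**C10–C11 (key step).** Tricycle 18 is cut at the cyclobutane bond that joins the two ketone α-carbons, giving cis-fused bicyclic bis-enone 16 through bis-enolate 17. Compared with the other cyclobutane bonds, this cut removes two stereocentres and one ring, and leaves a bicycle whose two ketones are already the functional groups needed later. It needs no leaving group or protecting group. Each ketone is kept as an enone so that kinetic base can only remove the α′-proton (C11–H2; C10–H, with C6 quaternary). The forward reaction must close a four-membered ring faster than the enolates couple between molecules.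

**C1=O and C7=C8.** Bis-enone 16 is simplified to dienone 15 by removing the C1 carbonyl oxygen (allylic oxidation forward), and 15 to triene 14 by opening C7=C8 (ring-closing metathesis forward). Metathesis is preferred to an aldol closure because the two alkenes are a vinyl ketone and the 1,1-dimethylallyl group that the first building block already carries. The C1 oxygen is introduced after ring closure because vinyl Grignard addition (step 7) would not tolerate a ring enone.

**C8–C9.** Vinyl ketone 14 comes from Weinreb amide 12 and vinylmagnesium bromide 13, and 12 from acid 11. This is a routine one-carbon-oxidation-level adjustment with no stereochemical consequence.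

**C4–C10 (the cis ring fusion).** Acid 11 is cut at C4–C10 by a retro-Ireland–Claisen step to propanoate 8. This bond was chosen for a sigmatropic construction because alkylation or conjugate addition next to the tert-alkyl group on C5 would place the new substituent trans. The rearrangement instead delivers carbon to C4 on the face that carried the allylic oxygen, so the cis relationship follows from the cis-1,4 arrangement in 8. Ester 8 comes by Mitsunobu inversion from trans-alcohol 6 and propanoic acid 7, and 6 by Luche reduction from enone 5. The configuration at C10 in 11–16 is irrelevant because that centre is enolised in the key step.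

**C5–C11 and C3=C4 (absolute configuration).** Cyclohexenone 5 is opened to aldehyde 2 and methyl vinyl ketone 3, via keto aldehyde 4. The enamine-catalysed Michael addition sets the single stereocentre (C5) from which all others follow. Aldehyde 2 is the reduction product of commercial ester 1, which already holds the quaternary C6 and the vinyl group used in the metathesis.

## Roads not taken

**Alternative 1:** Here C5–C11 and C1–C2 are cut together, and the seven-membered ring is the tether of an intramolecular Diels–Alder reaction. Heating the open-chain nitro triene A2 should let its 2-silyloxydiene (C2 to C5) add to the nitroalkene (C11=C1) and give the cis-fused nitro bicycle A1, with the rings joined at C5–C11.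

- Merits: both carbocycles form at once. C7, C9 and C10 are carried in from acyclic chemistry, so the C7/C9 problem that the chosen plan must solve with a chiral catalyst is settled before any ring exists; on that point this road is better.
- Weak points: A2 is a long linear target with three stereocentres and two sensitive π-systems. A cycloaddition through a five-atom tether is slow, and its endo/exo and facial selectivity relative to the chain stereocentres is open. The nitro group still has to become the C1 ketone. The cyclobutane is not yet made and would need a later polar C4–C10 closure after redox changes at both carbons. C3 would again need hydrogen on the shielded face.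
- Comparison: the chosen plan sets against the better C7/C9 control a much shorter, protecting-group-free sequence and direct formation of the cage bond, at the price of one unprecedented step.

**Alternative 2:** Here C3–C4 and C1–C11 are cut, so that the six-membered ring is annulated onto a purchased four-membered ring. Cyclobutanone A4, activated as a chiral pyrrolidine enamine, would be C-alkylated at C4 by (E)-but-2-enoyl chloride A5 and then acylated at C11, giving the bicyclo[3.1.1]heptanedione A3.

- Merits: the cyclobutane is bought and not made. The C3 methyl stereocentre is created in the ring-forming step, which is better than the chosen plan, where the methyl group must be added late and chemoselectively.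
- Weak points: the desymmetrising annulation on a strained enamine has little precedent. A3 is a bridged β-diketone containing a cyclobutanone, open to retro-Claisen cleavage. The whole seven-membered ring still has to be built across C5 and C10, including the quaternary C6 next to the four-membered ring and both carbinol centres. That is the larger half of the molecule, and its C7/C9 faces are as alike as in the chosen plan.
- Comparison: the chosen plan builds the hindered seven-membered ring early by metathesis and makes the cage last, and accepts a cuprate step in exchange.

**Alternative 3:** Here C7–C8 and C8–C9 are cut, i.e. C8 is inserted into a six-membered ring. cis-Decalone A7 would be ring-expanded by enol silylation, cyclopropanation, oxidative opening and elimination to cycloheptenone A6, which carries C1 as a ketal and C4 as an ether. The cage would be closed afterwards by alkylation of a C10 enolate at C4.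

- Merits: every reaction type is established, including the final cyclobutane closure; this is the lowest-risk road. The decalin stereochemistry comes from a cycloaddition, and C3 is set on a flexible ring.
- Weak points: it is the longest road and needs two protecting groups. The ring expansion depends on regioselective enolisation away from C10. The 4-exo-tet alkylation of a fully substituted enolate at a secondary centre competes with elimination. C7 still needs reagent control.
- Comparison: the chosen plan is shorter by what should be eight to ten operations and uses no protecting groups. What it must set against the security of this road is a fallback for its key step that borrows the same polar closure.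

Key step: step 10

Assumption: compounds 11, 12, 14, 15 and 16 are carried as mixtures of epimers at C10 (the former propanoate α-carbon), because this centre becomes planar in bis-enolate 17 and is rebuilt in step 10.

## Steps

Step 1
Reactants: 1 methyl 3,3-dimethylpent-4-enoate
Product: 2 3,3-dimethylpent-4-enal
Conditions: i-Bu2AlH (1.05 equiv), CH2Cl2, −78 °C; aqueous sodium potassium tartrate
Reagents that add atoms: none
Why: Partial reduction of an ester with i-Bu2AlH stops at the aluminium hemiacetal at low temperature and releases the aldehyde on work-up; the isolated vinyl group is inert.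

Step 2
Reactants: 2 3,3-dimethylpent-4-enal; 3 but-3-en-2-one (methyl vinyl ketone)
Product: 5 (R)-4-(2-methylbut-3-en-2-yl)cyclohex-2-en-1-one, via keto aldehyde 4 (not isolated)
Conditions: (S)-2-[methoxy(diphenyl)methyl]pyrrolidine (5 mol%), ethyl 3,4-dihydroxybenzoate (20 mol%), neat, 4 °C; then LiOH (cat.), i-PrOH, rt
Reagents that add atoms: none
Why: Enamine-catalysed Michael addition of an aldehyde to a vinyl ketone followed by intramolecular aldol condensation (organocatalytic Robinson-type annulation); the (S)-catalyst shields one face of the E-enamine so that the (S)-aldehyde 4 should form, which sets C5, and only the methyl ketone enolate can close a six-membered ring onto the aldehyde.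

Step 3
Reactants: 5 (R)-4-(2-methylbut-3-en-2-yl)cyclohex-2-en-1-one
Product: 6 (1R,4R)-4-(2-methylbut-3-en-2-yl)cyclohex-2-en-1-ol (trans)
Conditions: NaBH4, CeCl3·7H2O, MeOH, −78 °C
Reagents that add atoms: none
Why: Luche reduction is 1,2-selective; with the tert-alkyl group pseudo-equatorial, axial hydride attack should place the hydroxyl pseudo-equatorial, i.e. trans to the side chain.

Step 4
Reactants: 6 (1R,4R)-4-(2-methylbut-3-en-2-yl)cyclohex-2-en-1-ol; 7 propanoic acid
Product: 8 (1S,4R)-4-(2-methylbut-3-en-2-yl)cyclohex-2-en-1-yl propanoate (cis)
Conditions: PPh3, diisopropyl azodicarboxylate, THF, 0 °C → rt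
Reagents that add atoms: none
Why: Mitsunobu esterification inverts the carbinol centre and gives the cis ester, whose C–O bond can sit pseudo-axial for the next step; the crowded γ-carbon disfavours SN2′ attack.

Step 5
Reactants: 8 (1S,4R)-4-(2-methylbut-3-en-2-yl)cyclohex-2-en-1-yl propanoate
Product: 11 2-[(1S,6R)-6-(2-methylbut-3-en-2-yl)cyclohex-2-en-1-yl]propanoic acid (cis; epimers at the acid α-carbon), via silyl ketene acetal 9 (not isolated), via trimethylsilyl ester 10 (not isolated)
Conditions: LiN(i-Pr)2, THF, −78 °C; Me3SiCl, Et3N; −78 → 65 °C; 1 M HCl
Reagents that add atoms: none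
Why: Ireland–Claisen rearrangement: the ketene acetal carbon is delivered to the alkene terminus on the face that bears the C–O bond, so the new C4–C10 bond is cis to the tert-alkyl group on C5 and sets C4; the configuration at the acid α-carbon (C10) is immaterial.

Step 6
Reactants: 11 2-[(1S,6R)-6-(2-methylbut-3-en-2-yl)cyclohex-2-en-1-yl]propanoic acid
Product: 12 N-methoxy-N-methyl-2-[(1S,6R)-6-(2-methylbut-3-en-2-yl)cyclohex-2-en-1-yl]propanamide
Conditions: MeNHOMe·HCl, EDCI·HCl, HOBt (cat.), i-Pr2NEt, CH2Cl2, 0 °C → rt
Reagents that add atoms: N,O-dimethylhydroxylamine hydrochloride, CNOC.Cl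
Why: Carbodiimide amide coupling to the Weinreb amide; no stereocentre that matters is touched.

Step 7
Reactants: 12 N-methoxy-N-methyl-2-[(1S,6R)-6-(2-methylbut-3-en-2-yl)cyclohex-2-en-1-yl]propanamide; 13 vinylmagnesium bromide
Product: 14 4-[(1S,6R)-6-(2-methylbut-3-en-2-yl)cyclohex-2-en-1-yl]pent-1-en-3-one
Conditions: CH2=CHMgBr (1.5 equiv), THF, −78 → 0 °C; poured into cold 1 M HCl
Reagents that add atoms: none
Why: Weinreb ketone synthesis: the chelated tetrahedral adduct survives until the acidic quench, so one vinyl group is added and the vinyl ketone is released only on work-up.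

Step 8
Reactants: 14 4-[(1S,6R)-6-(2-methylbut-3-en-2-yl)cyclohex-2-en-1-yl]pent-1-en-3-one
Product: 15 cis-fused bicyclic dienone (4S,5R)-6,6,10-trimethylbicyclo[5.4.0]undeca-2,7-dien-9-one (atom numbers of the problem section; six-membered ring C1–C2=C3–C4–C5–C11, seven-membered ring C4–C5–C6–C7=C8–C9–C10)
Conditions: second-generation Grubbs catalyst (5 mol%), toluene (2 mM), 80 °C
Reagents that add atoms: none
Why: Ring-closing metathesis of a vinyl ketone with a terminal alkene; the two chains are held cis on adjacent ring carbons and the gem-dimethyl group favours closure of the cycloheptenone, while the unstrained ring alkene stays out.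

Step 9
Reactants: 15 cis-fused bicyclic dienone
Product: 16 cis-fused bicyclic bis-enone (4S,5R)-6,6,10-trimethylbicyclo[5.4.0]undeca-2,7-diene-1,9-dione (3-demethylhimachala-2,7-diene-1,9-dione)
Conditions: Rh2(cap)4 (cap = caprolactamate, 1 mol%), t-BuOOH (5 equiv), K2CO3, CH2Cl2, rt
Reagents that add atoms: tert-butyl hydroperoxide, CC(C)(C)OO
Why: Allylic C–H oxidation by tert-butylperoxyl radicals: hydrogen should be taken from the only unhindered allylic methylene (C1) and oxygen returned to the same carbon, since the other allyl terminus (C3) and the tertiary C4–H lie next to two branched carbons.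

Step 10
Reactants: 16 cis-fused bicyclic bis-enone
Product: 18 3-demethyllongipina-2,7-diene-1,9-dione (4S,5S,10R,11R), via dilithium bis-enolate 17 (not isolated)
Conditions: LiN(i-Pr)2 (2.3 equiv), THF, −78 °C, 16 added slowly at 0.01 M; then Fe(acac)3 (2.2 equiv) in THF, −78 °C → rt
Reagents that add atoms: none
Why: Proposed new method: Kinetic deprotonation takes each enone at its only available α′-position (C11–H2 of the cyclohexenone, C10–H of the cycloheptenone, whose γ-carbon C6 is quaternary) and gives the cross-conjugated bis-enolate 17. Trivalent iron oxidises one enolate to an α-keto radical, which adds to the carbon of the neighbouring enolate in a 4-exo-trig closure; a second equivalent oxidises the resulting ketyl radical anion, and this makes the otherwise reversible four-ring closure irreversible. The closest known reactions are intramolecular oxidative couplings of ketone, ester and amide enolates with Fe(acac)3 or divalent copper carboxylates, and the oxidative cyclisation of diester dianions to cycloalkane-1,2-dicarboxylates; closure of a cyclobutane between two ketone enolates of a fused bicycle has not been shown. The only ring closed is the cyclobutane C4–C5–C11–C10. Both new stereocentres (C10 and C11) are dictated by the cis ring fusion, because C10 hangs from C4 and C11 from C5 on the same side, so the bond can form in one way only and the C10 epimers of 16 converge. The step needs the intramolecular coupling to outrun dimerisation and α-oxidation, for which the gauche arrangement of C10 and C11 across C4–C5 and high dilution are relied on, and it needs regiodefined enolates, which the two enones secure. The product cannot enolise again at C10 (quaternary) or C11 (bridgehead) and should survive the medium.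

Step 11
Reactants: 18 3-demethyllongipina-2,7-diene-1,9-dione
Product: 19 longipin-7-ene-1,9-dione (3R,4S,5S,10R,11R)
Conditions: Me2CuLi (1.1 equiv, from MeLi and CuI), Et2O, −78 °C; aqueous NH4Cl
Reagents that add atoms: lithium dimethylcuprate, [Li+].C[Cu-]C
Why: Cuprate conjugate addition: the bicyclo[3.1.1]heptenone should be attacked at C3 from the side of the C5–H bridge, anti to the C10 methyl group, as is established for nopinone-derived enones, which sets C3; the lower enone should be slower because C7 is neopentylic.

Step 12
Reactants: 19 longipin-7-ene-1,9-dione
Product: 21 7-hydroxylongipinane-1,9-dione (3R,4S,5S,7R,10R,11R), via C7 pinacol boronate 20 (not isolated)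
Conditions: CuCl (5 mol%), NaOt-Bu (10 mol%), (R,R)-QuinoxP* (6 mol%), B2pin2 (1.1 equiv), MeOH (2 equiv), THF, rt; then H2O2 (30% aq), pH 7 phosphate buffer, 0 °C
Reagents that add atoms: hydrogen peroxide, OO
Why: Copper-catalysed enantioselective β-borylation of a cyclic enone followed by stereoretentive C–B oxidation; because the bridge lies in the local mirror plane of the cage the substrate has little bias of its own, so the chiral phosphine should decide the face of C7, and the ligand antipode that places boron on the side of C4 is the one used (the sense has to be read from the first run).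

Step 13
Reactants: 21 7-hydroxylongipinane-1,9-dione
Product: 22 7,9-dihydroxylongipinan-1-one (3R,4S,5S,7R,9R,10R,11R)
Conditions: Me4NBH(OAc)3 (5 equiv), MeCN/AcOH (1:1), −30 °C
Reagents that add atoms: none
Why: Hydroxyl-directed reduction (Evans–Saksena): the boron-bound C7 alkoxide delivers hydride to C9 on its own face and should give the trans-1,3-diol, which sets C9; the C1 ketone has no hydroxyl within reach and should not be reduced.

Step 14
Reactants: 22 7,9-dihydroxylongipinan-1-one; 23 angelic acid [(Z)-2-methylbut-2-enoic acid]
Product: 24 7,9-bis[(Z)-2-methylbut-2-enoyloxy]longipinan-1-one (3R,4S,5S,7R,9R,10R,11R), the target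
Conditions: 23 (6 equiv), 2,4,6-Cl3C6H2COCl, Et3N, toluene, rt; then 22, 75 °C
Reagents that add atoms: none
Why: Yamaguchi-type acylation through the mixed anhydride without a nucleophilic catalyst, the established way to place angelates on hindered secondary alcohols while keeping the Z geometry.

## Compound list

1 | methyl 3,3-dimethylpent-4-enoate | COC(=O)CC(C)(C)C=C | starting material
2 | 3,3-dimethylpent-4-enal | O=CCC(C)(C)C=C | intermediate
3 | but-3-en-2-one (methyl vinyl ketone) | CC(=O)C=C | starting material
4 | (S)-2-(2-methylbut-3-en-2-yl)-5-oxohexanal | O=C[C@@H](CCC(C)=O)C(C)(C)C=C | intermediate (not isolated)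
5 | (R)-4-(2-methylbut-3-en-2-yl)cyclohex-2-en-1-one | O=C1C=C[C@@H](CC1)C(C)(C)C=C | intermediate
6 | (1R,4R)-4-(2-methylbut-3-en-2-yl)cyclohex-2-en-1-ol (trans) | O[C@H]1C=C[C@@H](CC1)C(C)(C)C=C | intermediate
7 | propanoic acid | CCC(O)=O | starting material
8 | (1S,4R)-4-(2-methylbut-3-en-2-yl)cyclohex-2-en-1-yl propanoate (cis) | CCC(=O)O[C@@H]1C=C[C@@H](CC1)C(C)(C)C=C | intermediate
9 | (E)-trimethylsilyl ketene acetal of 8 | C/C=C(/O[Si](C)(C)C)O[C@@H]1C=C[C@@H](CC1)C(C)(C)C=C | intermediate (not isolated)
10 | trimethylsilyl 2-[(1S,6R)-6-(2-methylbut-3-en-2-yl)cyclohex-2-en-1-yl]propanoate | C[Si](C)(C)OC(=O)C(C)[C@H]1C=CCC[C@H]1C(C)(C)C=C | intermediate (not isolated)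
11 | 2-[(1S,6R)-6-(2-methylbut-3-en-2-yl)cyclohex-2-en-1-yl]propanoic acid (cis; α-epimers) | OC(=O)C(C)[C@H]1C=CCC[C@H]1C(C)(C)C=C | intermediate
12 | N-methoxy-N-methyl-2-[(1S,6R)-6-(2-methylbut-3-en-2-yl)cyclohex-2-en-1-yl]propanamide | CON(C)C(=O)C(C)[C@H]1C=CCC[C@H]1C(C)(C)C=C | intermediate
13 | vinylmagnesium bromide | C=C[Mg]Br | starting material
14 | 4-[(1S,6R)-6-(2-methylbut-3-en-2-yl)cyclohex-2-en-1-yl]pent-1-en-3-one | C=CC(=O)C(C)[C@H]1C=CCC[C@H]1C(C)(C)C=C | intermediate
15 | cis-fused (4S,5R)-6,6,10-trimethylbicyclo[5.4.0]undeca-2,7-dien-9-one (C10 epimers; numbering of the problem section) | C1C=C[C@H]2[C@@H](C1)C(C)(C)C=CC(=O)C2C | intermediate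
16 | cis-fused (4S,5R)-6,6,10-trimethylbicyclo[5.4.0]undeca-2,7-diene-1,9-dione (C10 epimers) | O=C1C=C[C@H]2[C@@H](C1)C(C)(C)C=CC(=O)C2C | intermediate
17 | dilithium bis-enolate of 16 (C1=C11 and C9=C10 enolates) | [Li+].[Li+].[O-]C1C=C[C@H]2[C@@H](C=1)C(C)(C)C=CC([O-])=C2C | intermediate (not isolated)
18 | 3-demethyllongipina-2,7-diene-1,9-dione (4S,5S,10R,11R) | C1=CC(=O)[C@]2(C)[C@@H]3[C@@H]([C@H]2C(=O)C=C3)C1(C)C | intermediate
19 | longipin-7-ene-1,9-dione (3R,4S,5S,10R,11R) | C1=CC(=O)[C@]2(C)[C@@H]3[C@@H]([C@H]2C(=O)C[C@H]3C)C1(C)C | intermediate
20 | 7-(4,4,5,5-tetramethyl-1,3,2-dioxaborolan-2-yl)longipinane-1,9-dione (boron on the C4 side of C7) | CC1(C)OB(OC1(C)C)[C@@H]1CC(=O)[C@]2(C)[C@@H]3[C@@H]([C@H]2C(=O)C[C@H]3C)C1(C)C | intermediate (not isolated)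
21 | 7-hydroxylongipinane-1,9-dione (3R,4S,5S,7R,10R,11R) | O[C@@H]1CC(=O)[C@]2(C)[C@@H]3[C@@H]([C@H]2C(=O)C[C@H]3C)C1(C)C | intermediate
22 | 7,9-dihydroxylongipinan-1-one (3R,4S,5S,7R,9R,10R,11R; trans-diol) | O[C@@H]1C[C@@H](O)[C@]2(C)[C@@H]3[C@@H]([C@H]2C(=O)C[C@H]3C)C1(C)C | intermediate
23 | angelic acid, (Z)-2-methylbut-2-enoic acid | C/C=C(/C)C(O)=O | starting material
24 | 7,9-bis[(Z)-2-methylbut-2-enoyloxy]longipinan-1-one (3R,4S,5S,7R,9R,10R,11R) | C/C=C(/C)C(=O)O[C@@H]1C[C@@H](OC(=O)/C(C)=C\C)[C@]2(C)[C@@H]3[C@@H]([C@H]2C(=O)C[C@H]3C)C1(C)C | target

## Step count and least certain steps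

Total: 14 steps. Longest linear sequence: 14 steps (from 1; the route is fully linear and uses no protecting groups).

**Step 10 (key step).** The most likely failure is that the second deprotonation, at the tertiary C10–H, lags behind the first. The mono-enolate would then be oxidised and couple between molecules, or add to the other carbonyl. The other risk is that the 4-exo closure is slower than intermolecular coupling even from the bis-enolate.

Fallback by known two-electron chemistry, from 16 back to 18: 16 is deprotonated once (LiN(i-Pr)2, 1 equiv, at the more accessible C11 methylene) and silylated to the trimethylsilyl dienol ether F1. N-Iodosuccinimide should iodinate C11 from the side away from the C6 substituent to give the 11-iodo enone F2 (iodine trans to C6). KOt-Bu in t-BuOH/THF then lets the C10 enolate displace iodide from the rear (enolate alkylation by an α-halo ketone, 4-exo-tet) and returns the route to 18.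

**Step 9.** Regiocontrol of the radical oxidation may be lost: hydrogen abstraction at the tertiary ring-fusion C4–H, or oxygen delivery to C3, would give regioisomeric enones and erode the cis fusion.

Fallback from 15 to 16: SeO2 (cat.) with t-BuOOH hydroxylates by an ene reaction and [2,3]-shift, which prefers a ring methylene to a methine, and should give the C1 allylic alcohol F3. MnO2 then oxidises F3 to 16.

**Step 11.** Chemoselectivity between the two enones may be insufficient, so that methyl is also delivered to C7.

Fallback from 18 to 21, by protecting the upper enone through its oxidation state: Luche reduction should take the less hindered C1 carbonyl (C9 is flanked by the quaternary C10) and give allylic alcohol F4. The borylation–oxidation of step 12 then acts on the only remaining enone and gives hydroxy ketone F5. MnO2 reoxidises the allylic alcohol alone to enone F6, and excess Me2CuLi adds to C3 to reach 21.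

**Step 12.** Facial selectivity may be poor if the catalyst is hampered by the two quaternary neighbours (C6, C10) and the substrate offers no bias.

Fallback from 19 to 21, by separation and recycling in place of catalyst control: alkaline t-BuOOH epoxidises the enone on both faces to epoxy ketones F7 (oxygen on the C4 side) and F8. Reductive opening at C8 with (PhSe)2/NaBH4/AcOH gives 21 and its C7 epimer F9, which are separated. F9 is dehydrated under acid back to 19 and recycled.

**Step 14.** Z-to-E isomerisation of the angeloyl group, or incomplete acylation of the two neopentyl-type carbinols, may occur under the forcing conditions.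

Fallback from 22 to 24, building the Z-alkene after acylation: 22 is esterified (DCC, DMAP) with 2-[bis(2,2,2-trifluoroethoxy)phosphoryl]propanoic acid to the bis(phosphonopropanoate) F10. Still–Gennari olefination (KN(SiMe3)2, 18-crown-6, acetaldehyde, THF, −78 °C) then converts both phosphonates into (Z)-2-methylbut-2-enoates, giving 24.

## Further compounds

F1 | step 10 | trimethylsilyl dienol ether of 16 (C1=C11 silyl enol ether) | C[Si](C)(C)OC1C=C[C@H]2[C@@H](C=1)C(C)(C)C=CC(=O)C2C
F2 | step 10 | 11-iodo derivative of 16 (iodine trans to C6) | O=C1C=C[C@H]2[C@@H]([C@H]1I)C(C)(C)C=CC(=O)C2C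
F3 | step 9 | 1-hydroxy derivative of 15 (allylic alcohol, both C1 epimers) | OC1C=C[C@H]2[C@@H](C1)C(C)(C)C=CC(=O)C2C
F4 | step 11 | 1-hydroxy-3-demethyllongipina-2,7-dien-9-one (hydroxyl on the C10 side) | C1=CC(=O)[C@]2(C)[C@@H]3[C@@H]([C@H]2[C@H](O)C=C3)C1(C)C
F5 | step 11 | 1,7-dihydroxy-3-demethyllongipin-2-en-9-one | O[C@@H]1CC(=O)[C@]2(C)[C@@H]3[C@@H]([C@H]2[C@H](O)C=C3)C1(C)C
F6 | step 11 | 7-hydroxy-3-demethyllongipin-2-ene-1,9-dione | O[C@@H]1CC(=O)[C@]2(C)[C@@H]3[C@@H]([C@H]2C(=O)C=C3)C1(C)C
F7 | step 12 | 7,8-epoxylongipinane-1,9-dione, oxygen on the C4 side | O4[C@@H]1[C@H]4C(=O)[C@]2(C)[C@@H]3[C@@H]([C@H]2C(=O)C[C@H]3C)C1(C)C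
F8 | step 12 | 7,8-epoxylongipinane-1,9-dione, oxygen on the C11 side | O4[C@H]1[C@@H]4C(=O)[C@]2(C)[C@@H]3[C@@H]([C@H]2C(=O)C[C@H]3C)C1(C)C
F9 | step 12 | 7-epi-7-hydroxylongipinane-1,9-dione | O[C@H]1CC(=O)[C@]2(C)[C@@H]3[C@@H]([C@H]2C(=O)C[C@H]3C)C1(C)C
F10 | step 14 | 7,9-bis{2-[bis(2,2,2-trifluoroethoxy)phosphoryl]propanoyloxy}longipinan-1-one | CC(C(=O)O[C@@H]1C[C@@H](OC(=O)C(C)P(=O)(OCC(F)(F)F)OCC(F)(F)F)[C@]2(C)[C@@H]3[C@@H]([C@H]2C(=O)C[C@H]3C)C1(C)C)P(=O)(OCC(F)(F)F)OCC(F)(F)F
A1 | alternative 1 | cis-fused nitro bicycle (rings joined at C5–C11; C1 nitro, C3=C4 triethylsilyl enol ether, C7 tert-butyldimethylsilyl ether, C9 4-methoxybenzyl ether, C10 methyl) | CC(C)(C)[Si](C)(C)O[C@@H]1C[C@@H](OCc3ccc(OC)cc3)[C@@H](C)[C@@H]2[C@@H]([N+](=O)[O-])CC(C)=C(O[Si](CC)(CC)CC)[C@@H]2C1(C)C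
A2 | alternative 1 | open-chain (E)-nitroalkene 2-(triethylsilyloxy)diene, precursor of A1 | C=C(C)/C(O[Si](CC)(CC)CC)=C/C(C)(C)[C@H](O[Si](C)(C)C(C)(C)C)C[C@@H](OCc1ccc(OC)cc1)[C@@H](C)/C=C/[N+](=O)[O-]
A3 | alternative 2 | 7-{[tert-butyl(diphenyl)silyl]oxymethyl}-4,7-dimethylbicyclo[3.1.1]heptane-2,6-dione (ketones at C1 and C5 of the target numbering) | CC(C)(C)[Si](c1ccccc1)(c1ccccc1)OC[C@]2(C)[C@@H]3C(=O)[C@H]2C(=O)C[C@H]3C
A4 | alternative 2 | 3-{[tert-butyl(diphenyl)silyl]oxymethyl}-3-methylcyclobutan-1-one | CC1(CO[Si](c2ccccc2)(c2ccccc2)C(C)(C)C)CC(=O)C1
A5 | alternative 2 | (E)-but-2-enoyl chloride | C/C=C/C(Cl)=O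
A6 | alternative 3 | cis-fused bicyclic cyclohept-7-en-9-one (rings joined at C5–C11; C1 ethylene ketal, C4 4-methoxybenzyl ether) | O=C1C=CC(C)(C)[C@@H]2[C@H]([C@@H]1C)C3(OCCO3)C[C@@H](C)[C@H]2OCc4ccc(OC)cc4
A7 | alternative 3 | cis-decalone precursor of A6 (C9 ketone, C1 ethylene ketal, C4 4-methoxybenzyl ether) | O=C1CC(C)(C)[C@@H]2[C@H]([C@@H]1C)C3(OCCO3)C[C@@H](C)[C@H]2OCc4ccc(OC)cc4
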